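## Structural features

The target is a furanoheliangolide: a ten-membered carbocycle (C1–C10) spanned by an oxygen bridge from C3 to C10, which makes C10, C1, C2, C3 and that oxygen a 3(2H)-furanone (ring B). It is fused at C6–C7 to an α-methylene-γ-butyrolactone (ring A: C6, C7, C11, C12 and the lactone oxygen, with C11=C13). The endocyclic C4=C5 alkene is trisubstituted and Z, carries the allylic C15 carbinol, and is cross-conjugated through C3=C2 with the C1 ketone. Three stereocentres are contiguous, C6 (R, lactone oxygen), C7 (R, bearing C11) and C8 (R, isobutyrate); the fourth, the fully substituted C10 (S), is separated from them by the C9 methylene. The exocyclic enoate and the dienone both accept nucleophiles, the C8 acyloxy group lies next to the vinylogously acidic C7–H and can be eliminated, and the furanone is a vinylogous ester, so strong bases, soft nucleophiles and late reductions must be avoided. The real difficulty is the C6–C7–C8 triad with its oxygen–carbon–oxygen pattern, together with closure of the strained, oxygen-bridged medium ring with a Z-trisubstituted alkene. The key step treats C7, a carbon-bearing centre between the oxygenated C6 and C8, as a 2,3-epoxy alcohol (C6–OH, C7–C8 epoxide) opened at C7 by carbon. It treats the C11=C13 methylene, with C12 on the C6 oxygen, as the remnant of a propargyl ether after a 5-exo-dig radical cyclisation.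

## Logic of the disconnections

**O–Si at C15.** 31 is traced to 30 by cutting the silicon–oxygen bond. The skeleton is unchanged, but the allylic alcohol is masked during ring closure. The forward step must be a non-basic desilylation that the enoate, the furanone and the ester tolerate.

**C4=C5.** Cutting this double bond opens the medium ring and reduces 30 to 29, in which rings A and B are joined only by the C7–C8–C9–C10 chain. It is the one ring bond whose two ends can be carried as simple terminal alkenes. The forward metathesis must join a vinyl group to a hindered 1,1-disubstituted alkene and give the Z geometry, which the bridged ring itself should impose.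

**O–C3 of ring B, then O–Si at C10.** Opening the furanone at its enol ether bond leads from 29 to the hydroxy ynone 28 and, with the tertiary oxygen silylated, to 27. The heterocycle becomes an alkyne and a ketone. The forward step needs a 5-endo-dig addition of the C10 hydroxyl to C3 and a desilylation that spares the C15 silyl ether.

**C1–C2.** 27 is taken back through the carbinol 26 to the aldehyde 19 and the enyne 24. This cut separates all of C2, C3, C4 and C15 as one small achiral piece. The forward addition must find the aldehyde in the presence of a lactone and an ester, which calls for low temperature and a cold quench.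

**C3–C4 of the small piece.** 24 is cut to 21 and 22, and 21 to 20. These are two steps from commercial materials. The coupling must deliver a terminal alkyne without a second coupling.

**Oxidation level at C12 and C1, and the C8 ester.** 19 is traced through 17 and 16 to 14 and 15: the lactone carbonyl and the aldehyde are removed as an ether CH2 and a silyl ether, and the ester as the free C8 alcohol. This exposes the methylene oxolane that the key step makes. The forward chromium oxidation must act at the C12 methylene, which is allylic and next to oxygen, and at the C1 carbinol only. For that reason C1 and C10 carry silyl ethers and not a benzyl-type ether, which hexavalent chromium would attack.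

**C7–C11.** 14 is cut to 13. Removing this one bond opens ring A to an epoxy propargyl ether in which C8 is held in the epoxide. The forward radical step must open the epoxide at C7, close 5-exo-dig, and place the C8 side chain trans to the C6 vinyl group.

**O–C12.** 13 is cut to 10 and 11. This is a plain etherification, which must not trigger epoxide migration.

**The C7–O–C8 epoxide.** 10 is traced to the dienol 9. One reagent-controlled epoxidation sets C7 and C8 and, as a kinetic resolution, selects C6. The price is that at most half of 9 can be used.

**C6–C7 and the C7=C8 π bond.** 9 comes from the ynol 8, and 8 from 5 and 6. The forward steps are an acetylide 1,2-addition and a trans-selective alkyne reduction.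

**C8–C9 and C10.** 5 is the bis-silyl ether of 4, which is cut at C8–C9 to 2 and 3; 2 comes from 1 by asymmetric epoxidation. This sets the isolated C10 centre in the first step and gives both oxygens of the C1/C10 diol one protecting group in a single operation.

## Other disconnections considered

**Alternative 1:** The cut is C7–C8. Forward, the seco aldehyde A2, a 3-(bromomethyl)butenolide that already carries the furanone and the Z-alkene, would be treated with CrCl2 (or zinc or indium metal). The allylmetal would add through C7 to the C8 aldehyde and give the macrocyclic alcohol A1, closing the carbocycle, creating C7 and C8 and moving the double bond to C11=C13.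
- In its favour: it is more convergent than the chosen plan. The methylene lactone appears without any allylic oxidation, so no hexavalent chromium is needed, and the ring closure does not depend on metathesis of a hindered diene. On these three points it is the better plan, and on step count it is at least the equal.
- Against it here: C7 and C8 would both be set inside a macrocyclic transition state with no reagent control. The C8 aldehyde of A2 is β to the furanone oxygen at C10 and could lose it by elimination. A2 also needs an enantiopure butenolide with an acidic C6–H.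
- Comparison: the chosen plan is the better on stereocontrol, because C8 comes from a Sharpless epoxide and C7 from an adjacent centre in a five-membered transition state.

**Alternative 2:** The cut is C1–C2 together with O–C3. Forward, the aldoxime A5 would be oxidised by NaOCl to a nitrile oxide, which would add to the terminal C2=C3 alkene of the diene and close both the isoxazoline and the carbocycle, giving A3. A drawing of this cycloadduct with a plain CH2 at C11 (A4) has lost C13 and could reach 31 only through a late α-methylenation; A3 restores the methylene.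
- In its favour: the regiochemistry of nitrile oxide addition to a terminal alkene is dependable, the isoxazoline masks the 1,3-dioxygenated C1–C3 unit, and the concerted closure needs no metal carbene. On mechanism it is the equal of the chosen ring closure, and on tolerance of the ring-closing reagent it is the better.
- Against it here: in A5 the C11=C13 enoate is a closer and more reactive dipolarophile than the diene. Removing it, as in A4, costs extra steps at the end. After closure, N–O cleavage, oxidation and cyclodehydration are still needed, and the reduction would have to spare the enoate.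
- Comparison: the chosen plan is shorter after ring closure and faces no competing π system in its key step.

**Alternative 3:** The cut is on both sides of C3, which would come from carbon monoxide. Forward, PdCl2(PPh3)2 and CuI under CO would join the vinyl iodide A7 and the alkyne A8 to give the hydroxy ynone A6.
- In its favour: three components are joined in one step, and A6 is a direct substrate for gold-catalysed furanone formation. The chosen plan needs addition, oxidation and desilylation to reach the same stage, so on convergence and step economy this alternative is the better; on the furanone chemistry the two are equal.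
- Against it here: it closes no ring. C7, C8 and the carbocycle would still have to be made by the allylation of alternative 1, with the same stereochemical uncertainty. The butenolide C6–H of A7 would meet an amine base, and direct coupling without CO could compete.
- Comparison: the chosen plan is the better on control of C7 and C8 and on the configurational safety of C6.

Key step: step 8

Remark: atom numbers are those of the germacrane skeleton used above, the target is taken as the (4Z,6R,7R,8R,10S) isomer, and reagent amounts are indicative.

## Route

Step 1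
Reactants: 1 methallyl alcohol
Product: 2 (R)-2-methylglycidol
Conditions: Ti(OiPr)4 (5 mol%), D-(−)-diisopropyl tartrate (6 mol%), t-BuOOH, 4 Å MS, CH2Cl2, −20 °C
Reagents that add atoms: tert-butyl hydroperoxide, CC(C)(C)OO
Why: Katsuki–Sharpless asymmetric epoxidation; with the D-(−)-tartrate the oxygen is delivered to the face that gives the (R)-epoxide, which fixes C10, and the C–O bond formed here becomes the C10–O bond of the furanone.

Step 2
Reactants: 2 (R)-2-methylglycidol; 3 lithium acetylide–ethylenediamine complex, LiC≡CH·H2NCH2CH2NH2
Product: 4 (2S)-2-methylpent-4-yne-1,2-diol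
Conditions: 3 (3 equiv), DMSO, 0 °C → rt; then H2O
Reagents that add atoms: none
Why: SN2 opening of the 2,2-disubstituted epoxide by acetylide at its unhindered CH2 (the future C9), a standard use of this reagent; the quaternary carbinol is not touched, and Payne migration of the alkoxide is degenerate and leads to the same diol.

Step 3
Reactants: 4 (2S)-2-methylpent-4-yne-1,2-diol
Product: 5 (4S)-4-methyl-4,5-bis(triethylsilyloxy)pent-1-yne
Conditions: Et3SiOTf (2.5 equiv), 2,6-lutidine, CH2Cl2, −78 → 0 °C
Reagents that add atoms: triethylsilyl trifluoromethanesulfonate, CC[Si](CC)(CC)OS(=O)(=O)C(F)(F)F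
Why: Silyl triflate with 2,6-lutidine silylates the primary and the tertiary hydroxyl in one operation; the two ethers differ enough in hindrance to be told apart by mild acid in step 10, and neither is attacked by the chromium oxidant of step 11.

Step 4
Reactants: 5 bis-silyl alkyne; 6 acrolein
Product: 8 (3RS,7S)-7-methyl-7,8-bis(triethylsilyloxy)oct-1-en-4-yn-3-ol (both C6 epimers), via lithium acetylide 7 (not isolated)
Conditions: n-BuLi, THF, −78 °C; then 6, −78 °C; H2O
Reagents that add atoms: none
Why: 1,2-addition of a lithium acetylide to an enal forms C6–C7; no selectivity at C6 is expected or needed, because step 6 selects the 6R epimer.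

Step 5
Reactants: 8 enynol
Product: 9 (3RS,4E,7S)-7-methyl-7,8-bis(triethylsilyloxy)octa-1,4-dien-3-ol
Conditions: NaAlH2(OCH2CH2OCH3)2, THF, 0 °C → rt; aq. KNaC4H4O6
Reagents that add atoms: none
Why: Hydroxyl-directed trans-hydroalumination of the propargylic alcohol followed by protonolysis should give only the (E)-allylic alcohol; the isolated vinyl group and the silyl ethers are inert to the aluminium hydride at this temperature.

Step 6
Reactants: 9 dienol (both C6 epimers)
Product: 10 (1R)-1-[(2R,3R)-3-[(2S)-2-methyl-2,3-bis(triethylsilyloxy)propyl]oxiran-2-yl]prop-2-en-1-ol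
Conditions: Ti(OiPr)4 (10 mol%), D-(−)-diisopropyl tartrate (15 mol%), t-BuOOH (0.55 equiv), 4 Å MS, CH2Cl2, −20 °C
Reagents that add atoms: tert-butyl hydroperoxide, CC(C)(C)OO
Why: Sharpless kinetic resolution of a secondary allylic alcohol; with the D-(−)-tartrate only the 6R epimer should be epoxidised quickly, at its (E)-disubstituted alkene and anti to the carbinol (erythro), so the reagent sets C7 and C8 and selects C6. For the 6S epimer the matched alkene is the slow terminal vinyl group, so with sub-stoichiometric hydroperoxide it should remain and be removed by chromatography.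

Step 7
Reactants: 10 epoxy alcohol; 11 propargyl bromide
Product: 13 (2S,3R)-2-[(1R)-1-(prop-2-yn-1-yloxy)prop-2-en-1-yl]-3-[(2S)-2-methyl-2,3-bis(triethylsilyloxy)propyl]oxirane, via sodium alkoxide 12 (not isolated)
Conditions: NaH, THF, 0 °C; then 11, n-Bu4NI (cat.), 0 °C → rt
Reagents that add atoms: none
Why: Williamson etherification of the alkoxide with a reactive propargylic halide under iodide catalysis; the aprotic medium and low temperature should prevent Payne migration of the epoxide and propargyl-to-allenyl isomerisation.

Step 8
Reactants: 13 epoxy propargyl ether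
Product: 14 (1R,3S)-3-methyl-1-[(2R,3R)-4-methylidene-2-vinyloxolan-3-yl]-3,4-bis(triethylsilyloxy)butan-1-ol
Conditions: (C5H5)2TiCl2 (2.5 equiv), Mn dust, THF, rt; the green solution added slowly to 13 in THF, rt; then aq. NaH2PO4
Reagents that add atoms: none
Why: (C5H5)2TiCl, formed from (C5H5)2TiCl2 and Mn, binds the epoxide oxygen and transfers one electron, breaking the C7–O bond so that tetravalent titanium stays on the C8 oxygen and a secondary radical is left at C7. This radical adds to the internal carbon of the propargyl ether in a 5-exo-dig closure (ring: C7, C6, O, C12, C11), forming C7–C11; the vinyl radical at C13 then takes a hydrogen atom from THF, or is reduced by a second trivalent titanium and protonated on work-up, leaving the C11=C13 methylene. The closest known reaction type is the titanocene chloride-mediated cyclisation of allyl and propargyl ethers of 2,3-epoxy alcohols to 3-substituted 4-methylene oxolanes. C7 is the only new stereocentre: it is planar at the radical stage and is controlled by the adjacent C6, whose vinyl group and the C8 side chain should take opposite faces of the forming ring, giving the 2,3-trans oxolane that the trans-fused lactone requires. C8 keeps the configuration from the epoxidation because its C–O bond is never broken, and C6 and C10 are spectators. The step needs homolysis at C7–O and not at C8–O, which is the sense observed for 2,3-epoxy ethers, where the C6 ether oxygen can also hold the titanium; a C8 radical would in any case have only a slower 6-exo path. It also needs cyclisation to outrun capture of the C7 radical by a second titanium (which would expel the C6 alkoxide and give an allylic alcohol) and a 1,2-vinyl shift through a cyclopropylcarbinyl radical; the oxygen in the tether speeds the 5-exo closure, and slow addition of the titanium reagent to dilute 13 keeps the trapping rate low.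

Step 9
Reactants: 14 methylene oxolane alcohol; 15 isobutyryl chloride
Product: 16 (1R,3S)-3-methyl-1-[(2R,3R)-4-methylidene-2-vinyloxolan-3-yl]-3,4-bis(triethylsilyloxy)butyl 2-methylpropanoate
Conditions: 15, pyridine, DMAP (cat.), CH2Cl2, 0 °C → rt
Reagents that add atoms: none
Why: DMAP-catalysed acylation of the secondary C8 alcohol installs the ester of the target at the first opportunity, so that it also protects C8 during the oxidations; the C8–O bond is not broken and the configuration is retained.

Step 10
Reactants: 16 bis-silyl ester
Product: 17 (1R,3S)-4-hydroxy-3-methyl-1-[(2R,3R)-4-methylidene-2-vinyloxolan-3-yl]-3-(triethylsilyloxy)butyl 2-methylpropanoate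
Conditions: PPTS (0.2 equiv), MeOH–CH2Cl2, 0 °C
Reagents that add atoms: none
Why: Acid-catalysed methanolysis removes a primary triethylsilyl ether much faster than the hindered tertiary one, so only the C1 hydroxyl should be freed; the ester and the allylic ether are stable to pyridinium tosylate.

Step 11
Reactants: 17 primary alcohol
Product: 19 (1R,3S)-3-methyl-1-[(2R,3R)-4-methylidene-5-oxo-2-vinyloxolan-3-yl]-4-oxo-3-(triethylsilyloxy)butyl 2-methylpropanoate, via aldehyde 18 (not isolated)
Conditions: CrO3·2C5H5N (20 equiv, from CrO3 and pyridine), CH2Cl2, rt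
Reagents that add atoms: chromium trioxide, O=[Cr](=O)=O
Why: Collins oxidation; the primary alcohol should go quickly to the non-enolisable aldehyde 18, and the excess reagent then oxidises the C12 methylene, which is allylic and next to the ring oxygen, to the lactone carbonyl. This is the known conversion of 3-methylene oxolanes into α-methylene-γ-butyrolactones, and anhydrous conditions keep the aldehyde from going further.

Step 12
Reactants: 20 2-bromoallyl alcohol
Product: 21 [(2-bromoprop-2-en-1-yl)oxy](tert-butyl)diphenylsilane
Conditions: t-BuPh2SiCl, imidazole, CH2Cl2, rt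
Reagents that add atoms: tert-butylchlorodiphenylsilane, CC(C)(C)[Si](Cl)(c1ccccc1)c1ccccc1
Why: Standard silylation of a primary alcohol; the tert-butyldiphenylsilyl ether is chosen because it should survive the HF·pyridine step that removes the triethylsilyl group in step 16.

Step 13
Reactants: 21 bromoalkene; 22 ethynylmagnesium bromide
Product: 24 tert-butyl[(2-methylidenebut-3-yn-1-yl)oxy]diphenylsilane, via ethynylzinc bromide 23 (not isolated)
Conditions: 22, ZnBr2, THF, 0 °C; then 21, Pd(PPh3)4 (5 mol%), THF, rt
Reagents that add atoms: none
Why: Negishi coupling; transmetalation to the alkynylzinc and coupling with the 2-bromoalkene on zerovalent palladium give the terminal enyne directly, with no alkyne protecting group to remove.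

Step 14
Reactants: 19 aldehyde lactone; 24 enyne
Product: 26 (1R,3S)-7-({[tert-butyl(diphenyl)silyl]oxy}methyl)-4-hydroxy-3-methyl-1-[(2R,3R)-4-methylidene-5-oxo-2-vinyloxolan-3-yl]-3-(triethylsilyloxy)oct-7-en-5-yn-1-yl 2-methylpropanoate (both carbinol epimers), via lithium acetylide 25 (not isolated)
Conditions: 24, n-BuLi, THF, −78 °C; then 19, −78 °C; AcOH, −78 °C
Reagents that add atoms: none
Why: Acetylide addition to an aldehyde at −78 °C should be much faster than attack on the hindered ester or the lactone; the new carbinol configuration is irrelevant because it is oxidised in step 15, and the cold acetic acid quench is meant to prevent silyl migration and base-induced loss of the C8 acyloxy group.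

Step 15
Reactants: 26 propargylic alcohol
Product: 27 (1R,3S)-7-({[tert-butyl(diphenyl)silyl]oxy}methyl)-3-methyl-1-[(2R,3R)-4-methylidene-5-oxo-2-vinyloxolan-3-yl]-4-oxo-3-(triethylsilyloxy)oct-7-en-5-yn-1-yl 2-methylpropanoate
Conditions: Dess–Martin periodinane, CH2Cl2, 0 °C → rt
Reagents that add atoms: none
Why: Dess–Martin oxidation of a secondary propargylic alcohol to the ynone under near-neutral conditions that leave silyl ethers, lactone, ester and alkenes untouched.

Step 16
Reactants: 27 silyloxy ynone
Product: 28 (1R,3S)-7-({[tert-butyl(diphenyl)silyl]oxy}methyl)-3-hydroxy-3-methyl-1-[(2R,3R)-4-methylidene-5-oxo-2-vinyloxolan-3-yl]-4-oxooct-7-en-5-yn-1-yl 2-methylpropanoate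
Conditions: HF·pyridine, pyridine, THF, 0 °C
Reagents that add atoms: none
Why: Buffered HF·pyridine cleaves a triethylsilyl ether much faster than a tert-butyldiphenylsilyl ether and, being non-basic, should spare the ynone, the ester and the methylene lactone.

Step 17
Reactants: 28 hydroxy ynone
Product: 29 (1R)-2-[(2S)-5-(3-{[tert-butyl(diphenyl)silyl]oxy}prop-1-en-2-yl)-2-methyl-3-oxo-2,3-dihydrofuran-2-yl]-1-[(2R,3R)-4-methylidene-5-oxo-2-vinyloxolan-3-yl]ethyl 2-methylpropanoate
Conditions: AuCl3 (5 mol%), CH2Cl2, rt
Reagents that add atoms: none
Why: AuCl3 activates the ynone alkyne and the C10 hydroxyl adds to C3 in a 5-endo-dig hydroalkoxylation; protodeauration gives the 3(2H)-furanone, a known gold-catalysed cycloisomerisation of α′-hydroxy ynones, with C10 untouched.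

Step 18
Reactants: 29 furanone diene
Product: 30 the C15 tert-butyldiphenylsilyl ether of 31
Conditions: second-generation Grubbs catalyst RuCl2(=CHPh)(PCy3)(H2IMes) (20 mol%), toluene (0.5 mM), 80 °C
Reagents that add atoms: none
Why: Ring-closing metathesis; the ruthenium carbene should load on the monosubstituted C5 vinyl group and close on the 1,1-disubstituted C4 alkene with loss of ethylene. Because the furanone already ties C3 to C10, the new ring is nine-membered counting the oxygen bridge and should only accommodate the required (Z)-alkene.

Step 19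
Reactants: 30 silyl ether
Product: 31 CNP0176924.2
Conditions: HF·pyridine, THF, 0 °C → rt
Reagents that add atoms: none
Why: Fluoride-mediated cleavage of the primary silyl ether under acidic, non-basic conditions that the methylene lactone, the furanone and the isobutyrate should tolerate.

## Compound list

1 | methallyl alcohol (2-methylprop-2-en-1-ol) | CC(=C)CO | starting material
2 | (R)-2-methylglycidol, [(2R)-2-methyloxiran-2-yl]methanol | C[C@@]1(CO)CO1 | intermediate
3 | lithium acetylide–ethylenediamine complex, LiC≡CH·H2NCH2CH2NH2 | [Li+].[C-]#C.NCCN | starting material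
4 | (2S)-2-methylpent-4-yne-1,2-diol | C#CC[C@](C)(O)CO | intermediate
5 | (4S)-4-methyl-4,5-bis(triethylsilyloxy)pent-1-yne | C#CC[C@](C)(O[Si](CC)(CC)CC)CO[Si](CC)(CC)CC | intermediate
6 | acrolein (prop-2-enal) | C=CC=O | starting material
7 | lithium acetylide of 5 | [Li]C#CC[C@](C)(O[Si](CC)(CC)CC)CO[Si](CC)(CC)CC | intermediate
8 | (3RS,7S)-7-methyl-7,8-bis(triethylsilyloxy)oct-1-en-4-yn-3-ol, both C6 epimers | C=CC(O)C#CC[C@](C)(O[Si](CC)(CC)CC)CO[Si](CC)(CC)CC | intermediate
9 | (3RS,4E,7S)-7-methyl-7,8-bis(triethylsilyloxy)octa-1,4-dien-3-ol, both C6 epimers | C=CC(O)/C=C/C[C@](C)(O[Si](CC)(CC)CC)CO[Si](CC)(CC)CC | intermediate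
10 | (1R)-1-[(2R,3R)-3-[(2S)-2-methyl-2,3-bis(triethylsilyloxy)propyl]oxiran-2-yl]prop-2-en-1-ol | O[C@H](C=C)[C@H]1O[C@@H]1C[C@](C)(O[Si](CC)(CC)CC)CO[Si](CC)(CC)CC | intermediate
11 | propargyl bromide (3-bromoprop-1-yne) | C#CCBr | starting material
12 | sodium alkoxide of 10 | [Na+].[O-][C@H](C=C)[C@H]1O[C@@H]1C[C@](C)(O[Si](CC)(CC)CC)CO[Si](CC)(CC)CC | intermediate
13 | (2S,3R)-2-[(1R)-1-(prop-2-yn-1-yloxy)prop-2-en-1-yl]-3-[(2S)-2-methyl-2,3-bis(triethylsilyloxy)propyl]oxirane | C#CCO[C@H](C=C)[C@H]1O[C@@H]1C[C@](C)(O[Si](CC)(CC)CC)CO[Si](CC)(CC)CC | intermediate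
14 | (1R,3S)-3-methyl-1-[(2R,3R)-4-methylidene-2-vinyloxolan-3-yl]-3,4-bis(triethylsilyloxy)butan-1-ol | C=C1CO[C@H](C=C)[C@H]1[C@H](O)C[C@](C)(O[Si](CC)(CC)CC)CO[Si](CC)(CC)CC | intermediate
15 | isobutyryl chloride (2-methylpropanoyl chloride) | CC(C)C(Cl)=O | starting material
16 | (1R,3S)-3-methyl-1-[(2R,3R)-4-methylidene-2-vinyloxolan-3-yl]-3,4-bis(triethylsilyloxy)butyl 2-methylpropanoate | C=C1CO[C@H](C=C)[C@H]1[C@H](OC(=O)C(C)C)C[C@](C)(O[Si](CC)(CC)CC)CO[Si](CC)(CC)CC | intermediate
17 | (1R,3S)-4-hydroxy-3-methyl-1-[(2R,3R)-4-methylidene-2-vinyloxolan-3-yl]-3-(triethylsilyloxy)butyl 2-methylpropanoate | C=C1CO[C@H](C=C)[C@H]1[C@H](OC(=O)C(C)C)C[C@](C)(O[Si](CC)(CC)CC)CO | intermediate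
18 | (1R,3S)-3-methyl-1-[(2R,3R)-4-methylidene-2-vinyloxolan-3-yl]-4-oxo-3-(triethylsilyloxy)butyl 2-methylpropanoate | C=C1CO[C@H](C=C)[C@H]1[C@H](OC(=O)C(C)C)C[C@](C)(O[Si](CC)(CC)CC)C=O | intermediate
19 | (1R,3S)-3-methyl-1-[(2R,3R)-4-methylidene-5-oxo-2-vinyloxolan-3-yl]-4-oxo-3-(triethylsilyloxy)butyl 2-methylpropanoate | C=C1C(=O)O[C@H](C=C)[C@H]1[C@H](OC(=O)C(C)C)C[C@](C)(O[Si](CC)(CC)CC)C=O | intermediate
20 | 2-bromoallyl alcohol (2-bromoprop-2-en-1-ol) | OCC(Br)=C | starting material
21 | [(2-bromoprop-2-en-1-yl)oxy](tert-butyl)diphenylsilane | C=C(Br)CO[Si](c1ccccc1)(c1ccccc1)C(C)(C)C | intermediate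
22 | ethynylmagnesium bromide | C#C[Mg]Br | starting material
23 | ethynylzinc bromide | C#C[Zn]Br | intermediate
24 | tert-butyl[(2-methylidenebut-3-yn-1-yl)oxy]diphenylsilane | C#CC(=C)CO[Si](c1ccccc1)(c1ccccc1)C(C)(C)C | intermediate
25 | lithium acetylide of 24 | [Li]C#CC(=C)CO[Si](c1ccccc1)(c1ccccc1)C(C)(C)C | intermediate
26 | (1R,3S)-7-({[tert-butyl(diphenyl)silyl]oxy}methyl)-4-hydroxy-3-methyl-1-[(2R,3R)-4-methylidene-5-oxo-2-vinyloxolan-3-yl]-3-(triethylsilyloxy)oct-7-en-5-yn-1-yl 2-methylpropanoate, both carbinol epimers | C=C1C(=O)O[C@H](C=C)[C@H]1[C@H](OC(=O)C(C)C)C[C@](C)(O[Si](CC)(CC)CC)C(O)C#CC(=C)CO[Si](c2ccccc2)(c2ccccc2)C(C)(C)C | intermediate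
27 | (1R,3S)-7-({[tert-butyl(diphenyl)silyl]oxy}methyl)-3-methyl-1-[(2R,3R)-4-methylidene-5-oxo-2-vinyloxolan-3-yl]-4-oxo-3-(triethylsilyloxy)oct-7-en-5-yn-1-yl 2-methylpropanoate | C=C1C(=O)O[C@H](C=C)[C@H]1[C@H](OC(=O)C(C)C)C[C@](C)(O[Si](CC)(CC)CC)C(=O)C#CC(=C)CO[Si](c2ccccc2)(c2ccccc2)C(C)(C)C | intermediate
28 | (1R,3S)-7-({[tert-butyl(diphenyl)silyl]oxy}methyl)-3-hydroxy-3-methyl-1-[(2R,3R)-4-methylidene-5-oxo-2-vinyloxolan-3-yl]-4-oxooct-7-en-5-yn-1-yl 2-methylpropanoate | C=C1C(=O)O[C@H](C=C)[C@H]1[C@H](OC(=O)C(C)C)C[C@](C)(O)C(=O)C#CC(=C)CO[Si](c2ccccc2)(c2ccccc2)C(C)(C)C | intermediate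
29 | (1R)-2-[(2S)-5-(3-{[tert-butyl(diphenyl)silyl]oxy}prop-1-en-2-yl)-2-methyl-3-oxo-2,3-dihydrofuran-2-yl]-1-[(2R,3R)-4-methylidene-5-oxo-2-vinyloxolan-3-yl]ethyl 2-methylpropanoate | C=C1C(=O)O[C@H](C=C)[C@H]1[C@H](OC(=O)C(C)C)C[C@]2(C)OC(=CC2=O)C(=C)CO[Si](c3ccccc3)(c3ccccc3)C(C)(C)C | intermediate
30 | C15 tert-butyldiphenylsilyl ether of 31 | C=C1C(=O)O[C@@H]2/C=C(/CO[Si](c4ccccc4)(c4ccccc4)C(C)(C)C)C3=CC(=O)[C@](C)(C[C@@H](OC(=O)C(C)C)[C@@H]12)O3 | intermediate
31 | CNP0176924.2, (4Z,6R,7R,8R,10S)-15-hydroxy-8-(2-methylpropanoyloxy)-1-oxo-3,10-epoxygermacra-2,4,11(13)-trien-12,6-olide | C=C1C(=O)O[C@@H]2/C=C(/CO)C3=CC(=O)[C@](C)(C[C@@H](OC(=O)C(C)C)[C@@H]12)O3 | target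

## Step count and least certain steps

Total: 19 steps. Longest linear sequence: 17 steps (steps 1–11 and 14–19); steps 12 and 13 make fragment 24.

**Step 8 (key step).** The most likely failure is capture of the C7 radical by a second titanium before it cyclises, followed by expulsion of the C6 alkoxide and loss of the tether. Homolysis at C8–O or weak facial bias at C7 would also lower the return. The fallback uses two-electron chemistry, sets out from 10 and returns at 14. Alkylation of 10 with 2,3-dibromopropene (NaH, THF) gives the 2-bromoallyl ether F1. Bromine–lithium exchange with t-BuLi at −78 °C, then BF3·OEt2, brings about a Parham-type 5-exo-tet opening of the epoxide at C7 by the vinyllithium. This opening is stereospecific, and inversion at C7 of this erythro epoxy ether gives the same trans oxolane, 14.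

**Step 18.** The carbene may fail to engage the hindered, electron-poor 1,1-disubstituted alkene next to the bulky silyl ether, so that the vinyl group oligomerises instead; ring strain in the bridged product adds to this. The fallback sets out from 29 and returns at 31. HF·pyridine first removes the silyl group to give the free allylic alcohol F2. The metathesis is then run on F2, which has a smaller group beside the reacting alkene and a free allylic hydroxyl of the kind known to assist ruthenium metathesis. This closes the ring directly to 31.

**Step 11.** Oxidation may occur at the tertiary C6–H, which is also allylic and next to oxygen, or stop short at C12, and material may be lost on the chromium residues. The fallback sets out from 17 and returns at 19. Catalytic SeO2 with t-BuOOH hydroxylates C12 by an ene reaction and [2,3]-shift, for which a ring CH2 is preferred over the C7 methine, giving the lactol F3. TEMPO with PhI(OAc)2 then oxidises the lactol to the lactone and the primary alcohol to the aldehyde, giving 19.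

**Step 6.** Discrimination between the C6 epimers may be incomplete, the vinyl group of the 6S epimer may be epoxidised, and at best half of 9 is converted. The fallback sets out from 5 and returns at 10.
- Acetylide 7 is trapped with paraformaldehyde to give the propargylic alcohol F4.
- NaAlH2(OCH2CH2OCH3)2 gives the (E)-allylic alcohol F5.
- A Katsuki–Sharpless epoxidation with the D-(−)-tartrate, now on a primary allylic alcohol and so not a resolution, gives the epoxy alcohol F6 with C7 and C8 set.
- Parikh–Doering oxidation gives the epoxy aldehyde F7.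
- Vinylmagnesium bromide at −78 °C should add anti to the epoxide C–O bond (Felkin–Anh) to give 10, after removal of the minor C6 epimer.

**Step 14.** The acetylide may attack the lactone carbonyl or deprotonate C7, with loss of the C8 acyloxy group, or the silyl group may migrate to the new alkoxide. The fallback sets out from 17 and returns at 27. Dess–Martin oxidation of 17 gives 18 as an isolated compound. Acetylide 25 adds to 18 while no lactone is present, giving the propargylic alcohol F8. CrO3·2C5H5N then oxidises the propargylic carbinol and C12 in one operation to give 27.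

## Further compounds

F1 | step 8 | (2S,3R)-2-[(1R)-1-[(2-bromoprop-2-en-1-yl)oxy]prop-2-en-1-yl]-3-[(2S)-2-methyl-2,3-bis(triethylsilyloxy)propyl]oxirane | C=C(Br)CO[C@H](C=C)[C@H]1O[C@@H]1C[C@](C)(O[Si](CC)(CC)CC)CO[Si](CC)(CC)CC
F2 | step 18 | (1R)-2-[(2S)-5-(3-hydroxyprop-1-en-2-yl)-2-methyl-3-oxo-2,3-dihydrofuran-2-yl]-1-[(2R,3R)-4-methylidene-5-oxo-2-vinyloxolan-3-yl]ethyl 2-methylpropanoate | C=C1C(=O)O[C@H](C=C)[C@H]1[C@H](OC(=O)C(C)C)C[C@]2(C)OC(=CC2=O)C(=C)CO
F3 | step 11 | (1R,3S)-4-hydroxy-1-[(2R,3R)-5-hydroxy-4-methylidene-2-vinyloxolan-3-yl]-3-methyl-3-(triethylsilyloxy)butyl 2-methylpropanoate, both lactol epimers | C=C1C(O)O[C@H](C=C)[C@H]1[C@H](OC(=O)C(C)C)C[C@](C)(O[Si](CC)(CC)CC)CO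
F4 | step 6 | (5S)-5-methyl-5,6-bis(triethylsilyloxy)hex-2-yn-1-ol | OCC#CC[C@](C)(O[Si](CC)(CC)CC)CO[Si](CC)(CC)CC
F5 | step 6 | (2E,5S)-5-methyl-5,6-bis(triethylsilyloxy)hex-2-en-1-ol | OC/C=C/C[C@](C)(O[Si](CC)(CC)CC)CO[Si](CC)(CC)CC
F6 | step 6 | [(2R,3R)-3-[(2S)-2-methyl-2,3-bis(triethylsilyloxy)propyl]oxiran-2-yl]methanol | OC[C@H]1O[C@@H]1C[C@](C)(O[Si](CC)(CC)CC)CO[Si](CC)(CC)CC
F7 | step 6 | (2S,3R)-3-[(2S)-2-methyl-2,3-bis(triethylsilyloxy)propyl]oxirane-2-carbaldehyde | O=C[C@H]1O[C@@H]1C[C@](C)(O[Si](CC)(CC)CC)CO[Si](CC)(CC)CC
F8 | step 14 | (1R,3S)-7-({[tert-butyl(diphenyl)silyl]oxy}methyl)-4-hydroxy-3-methyl-1-[(2R,3R)-4-methylidene-2-vinyloxolan-3-yl]-3-(triethylsilyloxy)oct-7-en-5-yn-1-yl 2-methylpropanoate, both carbinol epimers | C=C1CO[C@H](C=C)[C@H]1[C@H](OC(=O)C(C)C)C[C@](C)(O[Si](CC)(CC)CC)C(O)C#CC(=C)CO[Si](c2ccccc2)(c2ccccc2)C(C)(C)C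
A1 | alternative 1 | 8-hydroxy macrocycle with α-methylene lactone and C15 tert-butyldimethylsilyl ether | C=C1C(=O)O[C@@H]2/C=C(/CO[Si](C)(C)C(C)(C)C)C3=CC(=O)[C@](C)(C[C@@H](O)[C@@H]12)O3
A2 | alternative 1 | seco aldehyde: 3-(bromomethyl)butenolide joined through the Z-alkene to the furanone bearing the C8 aldehyde | BrCC1=C[C@H](OC1=O)/C=C(/CO[Si](C)(C)C(C)(C)C)C2=CC(=O)[C@](C)(CC=O)O2
A3 | alternative 2 | isoxazoline-bridged ten-membered carbocycle with C11=C13 restored (C3 epimer arbitrary) | C=C1C(=O)O[C@@H]2/C=C(/CO[Si](C)(C)C(C)(C)C)[C@@H]3CC(=NO3)[C@@](C)(O[Si](CC)(CC)CC)C[C@@H](OC(=O)C(C)C)[C@@H]12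
A4 | alternative 2 | the same cycloadduct drawn without C13, C11 being a plain CH2 | C1C(=O)O[C@@H]2/C=C(/CO[Si](C)(C)C(C)(C)C)[C@@H]3CC(=NO3)[C@@](C)(O[Si](CC)(CC)CC)C[C@@H](OC(=O)C(C)C)[C@@H]12
A5 | alternative 2 | C1 aldoxime of the open-chain diene lactone | C=C1C(=O)O[C@H](/C=C(/CO[Si](C)(C)C(C)(C)C)C=C)[C@H]1[C@H](OC(=O)C(C)C)C[C@](C)(O[Si](CC)(CC)CC)C=NO
A6 | alternative 3 | cross-conjugated 4-hydroxy-2-ynone joining both halves | O=C1O[C@H](/C=C(/CO[Si](C)(C)C(C)(C)C)C(=O)C#C[C@@](C)(O)CC(OC)OC)C=C1COCc2ccc(OC)cc2
A7 | alternative 3 | C4 vinyl iodide on the C6 butenolide with C13 p-methoxybenzyl ether | O=C1O[C@H](/C=C(/CO[Si](C)(C)C(C)(C)C)I)C=C1COCc2ccc(OC)cc2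
A8 | alternative 3 | (3S)-5,5-dimethoxy-3-methylpent-1-yn-3-ol | C#C[C@@](C)(O)CC(OC)OC
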